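## Retrosynthetic overview

- The target comes from a cis-8,9-diol ketone by double tigloylation. The diol comes from an α-ketol (hydride from the convex face), the ketol from enolate hydroxylation, and the two C-substituents from two conjugate additions to a bicyclic bis-enone (isopropenyl to ring B, methyl to ring A).
- Both rings of the bis-enone are closed in one flask by a double intramolecular aldol condensation of an acyclic keto-aldehyde. Ring A closes first on the free aldehyde; ring B closes after the acetal is cleaved in situ.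
- The acyclic precursor comes from an enamine-catalysed Michael addition of an α-branched aldehyde to hex-3-ene-2,5-dione, which sets the quaternary carbon.
- Building blocks: 2,5-dimethylfuran, methacrolein, 1,3-dioxolane.

Assumption: the L-proline sulfonamide catalyst and Rh/(S)-BINAP are taken to give the drawn configurations by analogy with the closest known cases; if a sense of induction is opposite, the antipodal catalyst or ligand is used.

## Route

Step 1
Reactants: 1 2,5-dimethylfuran
Product: 2 (Z)-hex-3-ene-2,5-dione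
Conditions: mCPBA (1.05 equiv), CH2Cl2, 0 °C
Reagents that add atoms: m-chloroperoxybenzoic acid, O=C(OO)c1cccc(Cl)c1
Why: Oxidative furan ring opening (peracid epoxidation of the electron-rich furan, then ring opening) gives the cis-enedione; no stereocentre is formed.

Step 2
Reactants: 3 methacrolein; 4 1,3-dioxolane
Product: 5 rac-3-(1,3-dioxolan-2-yl)-2-methylpropanal
Conditions: benzophenone (0.1 equiv), 1,3-dioxolane as solvent, hν (350 nm), rt
Reagents that add atoms: none
Why: Photosensitised hydrogen abstraction gives the 1,3-dioxolan-2-yl radical, which adds to the β-carbon of the enal (radical Giese-type hydroalkylation); the α-stereocentre is racemic and is erased in step 3.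

Step 3
Reactants: 5 rac-3-(1,3-dioxolan-2-yl)-2-methylpropanal; 2 (Z)-hex-3-ene-2,5-dione
Product: 6 (2S)-3-acetyl-2-[(1,3-dioxolan-2-yl)methyl]-2-methyl-5-oxohexanal (C3 epimers)
Conditions: N-(4-dodecylphenylsulfonyl)-L-prolinamide (20 mol %), ClCH2CH2Cl, 4 °C to rt
Reagents that add atoms: none
Why: Enamine-catalysed asymmetric Michael addition of the α-branched aldehyde to the doubly activated enedione creates the quaternary stereocentre under catalyst control (the sulfonamide N–H directs the acceptor to one enamine face), while the neighbouring acetyl-bearing centre is an epimerisable mixture that does not matter.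

Step 4
Reactants: 6 (2S)-3-acetyl-2-[(1,3-dioxolan-2-yl)methyl]-2-methyl-5-oxohexanal
Product: 9 (4aR,8aS)-4a-methyl-4a,5-dihydronaphthalene-2,8(1H,8aH)-dione, via monocyclic enone acetal 7 (not isolated), via monocyclic enone aldehyde 8 (not isolated)
Conditions: pyrrolidine (0.5 equiv), AcOH–H2O (4:1), 60 °C
Reagents that add atoms: none
Why: Two Robinson-type 6-(enolendo)-exo-trig aldol condensations run in one flask – the free neopentyl aldehyde closes ring A at once, slower hydrolysis of the dioxolane then frees the second aldehyde, which closes ring B – so both rings form in one operation with the quaternary centre untouched, and the epimerisable ring-fusion CH is corrected in step 5.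

Step 5
Reactants: 9 (4aR,8aS)-4a-methyl-4a,5-dihydronaphthalene-2,8(1H,8aH)-dione
Product: 10 (4aR,6S,8aS)-4a-methyl-6-(prop-1-en-2-yl)-4a,5,6,7-tetrahydronaphthalene-2,8(1H,8aH)-dione
Conditions: [Rh(cod)Cl]2 (2.5 mol %), (S)-BINAP (6 mol %), isopropenyl-Bpin (1.5 equiv), KOH (0.3 equiv), dioxane–H2O (10:1), 40 °C
Reagents that add atoms: 2-isopropenyl-4,4,5,5-tetramethyl-1,3,2-dioxaborolane, C=C(C)B1OC(C)(C)C(C)(C)O1
Why: Hayashi–Miyaura Rh-catalysed asymmetric 1,4-addition occurs only at the unhindered ring-B enone (the ring-A β-carbon is neopentylic), the ligand places the isopropenyl group on the face of the angular methyl group, and the base equilibrates C8a so that the cis-fused isomer with both groups equatorial is collected.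

Step 6
Reactants: 10 (4aR,6S,8aS)-4a-methyl-6-(prop-1-en-2-yl)-4a,5,6,7-tetrahydronaphthalene-2,8(1H,8aH)-dione
Product: 12 (3S,4aR,5S,8aS)-7-[(tert-butyldimethylsilyl)oxy]-4a,5-dimethyl-3-(prop-1-en-2-yl)-3,4,4a,5,8,8a-hexahydronaphthalen-1(2H)-one, via lithium enolate 11 (not isolated)
Conditions: Me2CuLi (1.5 equiv), Et2O, −78 to −40 °C; then TBSCl, HMPA, Et3N, −78 °C to rt
Reagents that add atoms: lithium dimethylcuprate, [Li+].C[Cu-]C; tert-butyldimethylsilyl chloride, CC(C)(C)[Si](C)(C)Cl
Why: Gilman cuprate conjugate addition to the remaining enone with O-silylation of the enolate; the methyl group enters from the convex face (the concave face is blocked by the axial C8a–C1 bond of ring B), which gives the cis-vicinal dimethyl pair and masks the ring-A ketone as its silyl enol ether.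

Step 7
Reactants: 12 (3S,4aR,5S,8aS)-7-[(tert-butyldimethylsilyl)oxy]-4a,5-dimethyl-3-(prop-1-en-2-yl)-3,4,4a,5,8,8a-hexahydronaphthalen-1(2H)-one
Product: 14 (2R,3R,4aR,5S,8aS)-7-[(tert-butyldimethylsilyl)oxy]-2-hydroxy-4a,5-dimethyl-3-(prop-1-en-2-yl)-3,4,4a,5,8,8a-hexahydronaphthalen-1(2H)-one, via lithium enolate 13 (not isolated)
Conditions: LDA (1.1 equiv), THF, −78 °C; then 2-(phenylsulfonyl)-3-phenyloxaziridine, −78 °C; aq. NH4Cl
Reagents that add atoms: 2-(phenylsulfonyl)-3-phenyloxaziridine, O=S(=O)(N1OC1c1ccccc1)c1ccccc1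
Why: Kinetic deprotonation at the CH2 flank of the only ketone followed by Davis enolate hydroxylation; oxygen is delivered anti to the adjacent isopropenyl group, giving the trans (equatorial) α-ketol, which is also the thermodynamic epimer.

Step 8
Reactants: 14 (2R,3R,4aR,5S,8aS)-7-[(tert-butyldimethylsilyl)oxy]-2-hydroxy-4a,5-dimethyl-3-(prop-1-en-2-yl)-3,4,4a,5,8,8a-hexahydronaphthalen-1(2H)-one
Product: 16 (4S,4aR,6R,7R,8S,8aS)-7,8-dihydroxy-4,4a-dimethyl-6-(prop-1-en-2-yl)octahydronaphthalen-2(1H)-one, via diol silyl enol ether 15 (not isolated)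
Conditions: L-Selectride (2.5 equiv), THF, −78 °C; then 1 M HCl, THF, rt
Reagents that add atoms: none
Why: Bulky-hydride ketone reduction in which axial attack is blocked by the axial C4a–C5 bond on the concave face, so hydride comes from the convex face and gives the axial alcohol cis to the neighbouring hydroxyl; the acid work-up hydrolyses the silyl enol ether to the ring-A ketone.

Step 9
Reactants: 16 (4S,4aR,6R,7R,8S,8aS)-7,8-dihydroxy-4,4a-dimethyl-6-(prop-1-en-2-yl)octahydronaphthalen-2(1H)-one
Product: 17 (1S,2R,3R,4aR,5S,8aS)-4a,5-dimethyl-7-oxo-3-(prop-1-en-2-yl)decahydronaphthalene-1,2-diyl bis[(2E)-2-methylbut-2-enoate] (target)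
Conditions: tigloyl chloride (5 equiv), DMAP (1 equiv), pyridine, CH2Cl2, 40 °C
Reagents that add atoms: (E)-2-methylbut-2-enoyl chloride, C/C=C(\C)C(Cl)=O
Why: DMAP-catalysed acyl transfer esterifies both secondary hydroxyls without touching any stereocentre, and the (E)-tigloyl geometry is the stable one.

## Compound list

1 | 2,5-dimethylfuran | Cc1ccc(C)o1 | starting material
2 | (Z)-hex-3-ene-2,5-dione | CC(=O)/C=C\C(C)=O | intermediate
3 | methacrolein | C=C(C)C=O | starting material
4 | 1,3-dioxolane | C1COCO1 | starting material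
5 | rac-3-(1,3-dioxolan-2-yl)-2-methylpropanal | CC(C=O)CC1OCCO1 | intermediate
6 | (2S)-3-acetyl-2-[(1,3-dioxolan-2-yl)methyl]-2-methyl-5-oxohexanal (C3 epimers) | O=C[C@@](C)(CC1OCCO1)C(C(C)=O)CC(C)=O | intermediate
7 | (4R)-5-acetyl-4-[(1,3-dioxolan-2-yl)methyl]-4-methylcyclohex-2-en-1-one (C5 epimers, not isolated) | O=C1C=C[C@@](C)(CC2OCCO2)C(C(C)=O)C1 | intermediate
8 | 2-[(1R)-6-acetyl-1-methyl-4-oxocyclohex-2-en-1-yl]acetaldehyde (C6 epimers, not isolated) | O=C1C=C[C@@](C)(CC=O)C(C(C)=O)C1 | intermediate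
9 | (4aR,8aS)-4a-methyl-4a,5-dihydronaphthalene-2,8(1H,8aH)-dione (cis isomer drawn; C8a equilibrates) | C[C@@]12C=CC(=O)C[C@@H]1C(=O)C=CC2 | intermediate
10 | (4aR,6S,8aS)-4a-methyl-6-(prop-1-en-2-yl)-4a,5,6,7-tetrahydronaphthalene-2,8(1H,8aH)-dione | C=C(C)[C@H]1C[C@@]2(C)[C@H](CC(=O)C=C2)C(=O)C1 | intermediate
11 | lithium enolate of the methyl 1,4-adduct of 10 (not isolated) | C=C(C)[C@H]1C[C@@]2(C)[C@H](CC(O[Li])=C[C@@H]2C)C(=O)C1 | intermediate
12 | (3S,4aR,5S,8aS)-7-[(tert-butyldimethylsilyl)oxy]-4a,5-dimethyl-3-(prop-1-en-2-yl)-3,4,4a,5,8,8a-hexahydronaphthalen-1(2H)-one | C=C(C)[C@H]1C[C@@]2(C)[C@H](CC(O[Si](C)(C)C(C)(C)C)=C[C@@H]2C)C(=O)C1 | intermediate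
13 | lithium C1–C2 enolate of 12 (not isolated) | C=C(C)[C@H]1C[C@@]2(C)[C@H](CC(O[Si](C)(C)C(C)(C)C)=C[C@@H]2C)C(O[Li])=C1 | intermediate
14 | (2R,3R,4aR,5S,8aS)-7-[(tert-butyldimethylsilyl)oxy]-2-hydroxy-4a,5-dimethyl-3-(prop-1-en-2-yl)-3,4,4a,5,8,8a-hexahydronaphthalen-1(2H)-one | C=C(C)[C@H]1C[C@@]2(C)[C@H](CC(O[Si](C)(C)C(C)(C)C)=C[C@@H]2C)C(=O)[C@@H]1O | intermediate
15 | (1S,2R,3R,4aR,5S,8aS)-7-[(tert-butyldimethylsilyl)oxy]-4a,5-dimethyl-3-(prop-1-en-2-yl)-1,2,3,4,4a,5,8,8a-octahydronaphthalene-1,2-diol (not isolated) | C=C(C)[C@H]1C[C@@]2(C)[C@H](CC(O[Si](C)(C)C(C)(C)C)=C[C@@H]2C)[C@H](O)[C@@H]1O | intermediate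
16 | (4S,4aR,6R,7R,8S,8aS)-7,8-dihydroxy-4,4a-dimethyl-6-(prop-1-en-2-yl)octahydronaphthalen-2(1H)-one | C=C(C)[C@H]1C[C@@]2(C)[C@H](CC(=O)C[C@@H]2C)[C@H](O)[C@@H]1O | intermediate
17 | (1S,2R,3R,4aR,5S,8aS)-4a,5-dimethyl-7-oxo-3-(prop-1-en-2-yl)decahydronaphthalene-1,2-diyl bis[(2E)-2-methylbut-2-enoate] | C=C(C)[C@H]1C[C@@]2(C)[C@H](CC(=O)C[C@@H]2C)[C@H](OC(=O)/C(C)=C/C)[C@@H]1OC(=O)/C(C)=C/C | target

## Step count and risks

Total step count: 9. Longest linear sequence: 8 steps (2 → 3 → 4 → 5 → 6 → 7 → 8 → 9; the branch through step 1 is equally long).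

Steps most likely to fail:

**Step 3 (ee at the quaternary centre, reactivity of the α-branched aldehyde).** The fallback sets out from 5 and returns at 6, using a stoichiometric chiral auxiliary instead of a catalyst. Aldehyde 5 is condensed with the appropriate 1-phenylethylamine enantiomer (the one leading to (2S)-6) to the imine F1. Its secondary enamine tautomer adds to enedione 2 in an aza-ene-type Michael reaction (neat or THF, rt) to give the adduct imine F2. Buffered aqueous acetic acid then hydrolyses F2 to 6 and returns the auxiliary.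

**Step 4 (competing five-ring aldol modes, and the ring-fusion epimer ratio of 9).**

**Step 6 (face selectivity of the methyl addition next to the quaternary carbon).** The fallback sets out from 10 and returns at 12, replacing C–C bond formation by C–H bond formation at the new stereocentre. Compound 10 is methylated without regard to configuration (Me2CuLi, TMSCl) to the trimethylsilyl enol ether F3 as an epimer mixture. Saegusa–Ito oxidation (Pd(OAc)2, MeCN) converts F3 to the β-methyl enone F4. Conjugate hydride delivery with Stryker's reagent in the presence of TBSCl then puts hydrogen on the face the methyl group had wrongly taken, so the same facial bias gives 12 directly.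

## Further compounds

F1 | step 3 | (E)-N-(1-phenylethyl)-3-(1,3-dioxolan-2-yl)-2-methylpropan-1-imine (hand of the auxiliary not drawn here or in F2) | CC(/N=C/C(C)CC1OCCO1)c1ccccc1
F2 | step 3 | (4S)-3-acetyl-4-[(1,3-dioxolan-2-yl)methyl]-4-methyl-5-[(1-phenylethyl)imino]pentyl methyl ketone (imine of 6, C3 epimers) | CC(/N=C/[C@@](C)(CC1OCCO1)C(C(C)=O)CC(C)=O)c1ccccc1
F3 | step 6 | (3S,4aR,8aS)-4a,5-dimethyl-3-(prop-1-en-2-yl)-7-[(trimethylsilyl)oxy]-3,4,4a,5,8,8a-hexahydronaphthalen-1(2H)-one (C5 epimers) | C=C(C)[C@H]1C[C@@]2(C)[C@H](CC(O[Si](C)(C)C)=CC2C)C(=O)C1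
F4 | step 6 | (4aS,6S,8aS)-4,4a-dimethyl-6-(prop-1-en-2-yl)-4a,5,6,7-tetrahydronaphthalene-2,8(1H,8aH)-dione | C=C(C)[C@H]1C[C@@]2(C)[C@H](CC(=O)C=C2C)C(=O)C1
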